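**Plan**

- Retrosynthesis: the C1 methylidene and the C15 acetate come off first. Then both C–O bonds of the bicycle, C12–O18 and O13–C14, are cut in one operation to an open aldehyde dihydroxy diester. C12 and C14 are rejoined as a cyclopentanone (enol ether ozonolysis in the forward sense). Last, the C9–C11 bond is cut between a tertiary radical of a cis-hydroazulene and a cyclopentenone.
- Enabling feature: in the 2,7-dioxabicyclo[3.2.1]octan-3-one (bridgeheads C12 and C16, one-atom bridge C11, lactone bridge O13–C14–C15, ether bridge C17–O18) C15 and C17 carry the same groups in mirror-image configuration. With both rings open, C16 sits in a meso-type 2,4-dihydroxyglutarate whose arms differ only through C11, so a reversible acid-catalysed closure can let C11 assign one arm to the tetrahydrofuran and the other to the lactone.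
- Forward order: seven-membered ring by ring expansion; five-membered ring by asymmetric conjugate addition and gold-catalysed cyclization; cyclopentenone from a commercial bicyclic lactone; C9–C11 coupling; cleavage of the cyclopentanone; tetrahydrofuran (lactol) and lactone rings in the cascade; acetylation, ketal removal, methylenation.
- Stereochemistry: C6 from the copper–phosphoramidite catalyst; C10 from the cis-selective cyclization; C15 and C16 from the lactone; C17 from convex-face hydroxylation; C9 and C11 from the radical coupling (convex face of the hydroazulene, anti to the C16 side chain); C12 from the constraint of the bicycle.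

Key step: step 16

Locants: C1–C10 are the hydroazulene carbons (C1 carries the methylidene, C5 the gem-dimethyl group, C6 and C10 are the ring fusion, C9 is the quaternary carbon); C11–O18 are the bicycle atoms named above; C19 is the ester carbon on C17. HAz = (1S,3aR,8aR)-8,8-(ethylenedioxy)-1,4,4-trimethyldecahydroazulen-1-yl, the ketal-protected hydroazulenyl group bonded through C9.

Assumption: bis[4-(trimethylsilyl)but-3-yn-1-yl]zinc is treated as a reagent, made just before use from commercial (4-bromobut-1-yn-1-yl)trimethylsilane (Mg; ZnCl2; magnesium halides precipitated with 1,4-dioxane).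

**Route**

Step 1
Reactants: 1 3-methylcyclohex-2-en-1-one
Product: 2 [(3,3-dimethylcyclohex-1-en-1-yl)oxy]trimethylsilane
Conditions: MeMgBr, CuBr·SMe2 (5 mol %), TMSCl, DMPU, THF, −78 → 0 °C
Reagents that add atoms: methylmagnesium bromide, C[Mg]Br; chlorotrimethylsilane, C[Si](C)(C)Cl
Why: Copper-catalysed conjugate addition of the Grignard reagent with in situ silylation builds the gem-dimethyl carbon and fixes the enol ether on the side of that carbon, a regiochemistry that direct enolization of 3,3-dimethylcyclohexanone would not give; no stereocenter is formed.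

Step 2
Reactants: 2 [(3,3-dimethylcyclohex-1-en-1-yl)oxy]trimethylsilane
Product: 3 [(5,5-dimethylbicyclo[4.1.0]heptan-1-yl)oxy]trimethylsilane (racemate)
Conditions: Et2Zn, CH2I2, CH2Cl2, 0 °C → rt
Reagents that add atoms: diiodomethane, ICI
Why: Furukawa-type Simmons–Smith cyclopropanation is fast on electron-rich silyl enol ethers, and the two stereocenters of the racemic cyclopropane are destroyed in the next step.

Step 3
Reactants: 3 [(5,5-dimethylbicyclo[4.1.0]heptan-1-yl)oxy]trimethylsilane
Product: 5 4,4-dimethylcyclohept-2-en-1-one, via β-chloro ketone 4 (not isolated)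
Conditions: FeCl3, DMF, 0 °C → rt; then NaOAc, MeOH, reflux
Reagents that add atoms: none
Why: Ito–Saegusa ring expansion: FeCl3 oxidizes the siloxycyclopropane to an alkoxy radical that opens the internal bond to the β-chloro cycloheptanone, and acetate eliminates HCl (E1cB) to the enone with the gem-dimethyl carbon at the γ-position.

Step 4
Reactants: 5 4,4-dimethylcyclohept-2-en-1-one
Product: 7 TBS enol ether of (3R)-4,4-dimethyl-3-[4-(trimethylsilyl)but-3-yn-1-yl]cycloheptanone, via zinc enolate 6 (not isolated)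
Conditions: Cu(OTf)2 (2 mol %), (S,R,R)-phosphoramidite ligand [(S)-binaphthol / bis((R)-1-phenylethyl)amine] (4 mol %), [Me3SiC≡C(CH2)2]2Zn, toluene, −30 °C; then TBSOTf, −30 → 0 °C
Reagents that add atoms: bis[4-(trimethylsilyl)but-3-yn-1-yl]zinc, C[Si](C)(C)C#CCC[Zn]CCC#C[Si](C)(C)C; tert-butyldimethylsilyl trifluoromethanesulfonate, CC(C)(C)[Si](C)(C)OS(=O)(=O)C(F)(F)F
Why: Copper–phosphoramidite-catalysed asymmetric 1,4-addition of a dialkylzinc tolerates seven-membered enones and 4,4-disubstitution and sets C6 under catalyst control (this ligand enantiomer adds to the face that gives (S)-3-alkylcycloalkanones, which is the R descriptor here because the gem-dimethyl carbon outranks the carbonyl side), and O-silylation of the zinc enolate fixes the enol ether at C1–C10.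

Step 5
Reactants: 7 TBS enol ether with silylated alkyne
Product: 8 {[(3R)-3-(but-3-yn-1-yl)-4,4-dimethylcyclohept-1-en-1-yl]oxy}(tert-butyl)dimethylsilane
Conditions: AgNO3 (10 mol %), acetone/H2O, rt
Reagents that add atoms: none
Why: Silver-catalysed protodesilylation of the alkynylsilane runs through a silver acetylide under neutral aqueous conditions that should leave the TBS enol ether and C6 untouched.

Step 6
Reactants: 8 TBS enol ether with terminal alkyne
Product: 9 (3aR,8aR)-8,8-dimethyl-3-methylideneoctahydroazulen-4(1H)-one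
Conditions: Ph3PAuCl (5 mol %), AgBF4 (5 mol %), CH2Cl2/MeOH (10:1), rt
Reagents that add atoms: none
Why: Gold-catalysed Conia-ene-type carbocyclization (5-exo-dig attack of the silyl enol ether on the gold-activated alkyne) forms C9–C10; the three-atom tether on C6 can reach only its own face of C10, so the ring fusion should be cis (H6 and H10 syn), and protodeauration leaves the exocyclic methylene at C9.

Step 7
Reactants: 9 (3aR,8aR)-8,8-dimethyl-3-methylideneoctahydroazulen-4(1H)-one
Product: 10 (3aR,8aR)-4,4-(ethylenedioxy)-8,8-dimethyl-3-methylidenedecahydroazulene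
Conditions: TMSOCH2CH2OTMS, TMSOTf (cat.), CH2Cl2, −78 → −20 °C
Reagents that add atoms: 1,2-bis(trimethylsilyloxy)ethane, C[Si](C)(C)OCCO[Si](C)(C)C
Why: Noyori ketalization at low temperature protects the hindered ketone without moving the β,γ-double bond into conjugation or epimerizing C10.

Step 8
Reactants: 11 (1R,5S)-2-oxabicyclo[3.3.0]oct-6-en-3-one
Product: 13 (3R,3aR,6aR)-3-hydroxy-3,3a,6,6a-tetrahydro-2H-cyclopenta[b]furan-2-one, via potassium enolate 12 (not isolated)
Conditions: KHMDS, THF, −78 °C; 2-(phenylsulfonyl)-3-phenyloxaziridine, −78 °C; aq. NH4Cl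
Reagents that add atoms: 2-(phenylsulfonyl)-3-phenyloxaziridine, O=S(=O)(c1ccccc1)N1OC1c1ccccc1
Why: Enolate oxidation with a sulfonyloxaziridine (Davis oxidation): the reagent approaches the enolate of the cis-fused bicyclic lactone from its convex face, so the new hydroxyl on C17 should be exo, cis to the ring-fusion hydrogens.

Step 9
Reactants: 13 hydroxy lactone
Product: 15 methyl (2R)-2-hydroxy-2-[(1S,5R)-5-hydroxycyclopent-2-en-1-yl]acetate, via potassium carboxylate 14 (not isolated)
Conditions: KOH (1.05 equiv), MeOH/H2O, 0 °C; evaporate; MeI, DMF, rt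
Reagents that add atoms: potassium hydroxide, [K+].[OH-]; iodomethane, CI
Why: Saponification followed by O-alkylation of the carboxylate under neutral conditions opens the γ-lactone to the methyl ester without supplying the acid or base that the cis γ-hydroxy ester needs to close again; no stereocenter is touched.

Step 10
Reactants: 15 dihydroxy ester (used at once)
Product: 16 methyl (2R)-2-[(tert-butyldimethylsilyl)oxy]-2-[(1S,5R)-5-[(tert-butyldimethylsilyl)oxy]cyclopent-2-en-1-yl]acetate
Conditions: TBSOTf, 2,6-lutidine, CH2Cl2, −78 → 0 °C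
Reagents that add atoms: tert-butyldimethylsilyl trifluoromethanesulfonate, CC(C)(C)[Si](C)(C)OS(=O)(=O)C(F)(F)F
Why: Silylation with the silyl triflate and a hindered base caps both secondary hydroxyls at low temperature faster than relactonization can occur.

Step 11
Reactants: 16 bis-silyl ether
Product: 17 methyl (2R)-2-[(tert-butyldimethylsilyl)oxy]-2-[(1S,5S)-5-[(tert-butyldimethylsilyl)oxy]-4-oxocyclopent-2-en-1-yl]acetate
Conditions: CrO3, 3,5-dimethylpyrazole, CH2Cl2, −20 °C
Reagents that add atoms: chromium trioxide, O=[Cr](=O)=O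
Why: Allylic oxidation with the CrO3–3,5-dimethylpyrazole complex should convert the only allylic methylene (C14) into the enone carbonyl, the tertiary allylic C16–H being shielded by its two branched neighbours.

Step 12
Reactants: 10 ketal alkene; 17 cyclopentenone
Product: 18 methyl (2R)-2-[(tert-butyldimethylsilyl)oxy]-2-[(1S,2R,5S)-5-[(tert-butyldimethylsilyl)oxy]-4-oxo-2-HAz-cyclopentyl]acetate
Conditions: Fe(acac)3 (0.3 equiv), PhSiH3, EtOH/ethylene glycol (5:1), 60 °C
Reagents that add atoms: none
Why: Iron hydride-initiated reductive olefin–enone coupling (hydrogen-atom transfer followed by Giese addition): the tertiary C9 radical from the 1,1-disubstituted alkene should add to the enone β-carbon C11 through the convex face of the cis-hydroazulene (anti to C1, setting C9) and anti to the side chain on C16 (setting C11), as expected for tertiary radicals adding to 4-substituted cyclopentenones.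

Step 13
Reactants: 18 coupled ketone
Product: 19 trimethylsilyl enol ether of 18 (C12=C14)
Conditions: LiHMDS, TMSCl (premixed), THF, −78 °C
Reagents that add atoms: chlorotrimethylsilane, C[Si](C)(C)Cl
Why: Kinetic enolization of an α-silyloxy ketone with a lithium amide under in situ silylation takes place at the methylene on the far side of the carbonyl (C12), which marks the C12–C14 bond for cleavage.

Step 14
Reactants: 19 silyl enol ether
Product: 21 dimethyl (2S,3s,4R)-2,4-bis[(tert-butyldimethylsilyl)oxy]-3-[(1R)-2-oxo-1-HAz-ethyl]pentanedioate, via aldehyde acid 20 (not isolated)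
Conditions: O3, CH2Cl2/MeOH, −78 °C; Me2S; then TMSCHN2, toluene/MeOH, 0 °C
Reagents that add atoms: ozone, [O-][O+]=O; (trimethylsilyl)diazomethane, C[Si](C)(C)C=[N+]=[N-]
Why: Ozonolysis of a silyl enol ether cleaves C12=C14 to an aldehyde (C12) and a carboxylic acid (C14), the oxidation levels the cascade needs, and esterification with the diazo reagent is neutral, so C11 next to the aldehyde should not epimerize.

Step 15
Reactants: 21 bis-silyl aldehyde diester
Product: 22 dimethyl (2S,3s,4R)-2,4-dihydroxy-3-[(1R)-2-oxo-1-HAz-ethyl]pentanedioate (expected in equilibrium with its lactols)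
Conditions: HF·pyridine, pyridine, THF, 0 °C → rt
Reagents that add atoms: none
Why: Fluoride-mediated cleavage of both secondary TBS ethers frees the two carbinols without base (no epimerization α to the aldehyde) and without opening the dioxolane.

Step 16
Reactants: 22 aldehyde dihydroxy diester
Product: 24 methyl (1S,4S,5S,6R,8R)-4-hydroxy-3-oxo-8-HAz-2,7-dioxabicyclo[3.2.1]octane-6-carboxylate, via lactol 23 (not isolated)
Conditions: CSA (0.2 equiv), toluene, 5 Å molecular sieves, 60 °C
Reagents that add atoms: none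
Why: Acid-catalysed ring–chain tautomerism first adds the C17 hydroxyl to the C12 aldehyde (5-exo-trig, lactol 23), and the lactol hydroxyl O13 then attacks the C14 methyl ester (6-exo-trig acyl substitution) with loss of methanol, which the sieves take up. The closest known reaction type is the acid-mediated closure of hydroxy aldehydes bearing an ester or acid to dioxabicyclic acetal-lactones by lactolization and translactonization. The only new stereocenter, C12, is fixed by the bicycle, because only the lactol epimer whose hydroxyl lies on the side of the C15 arm can bridge and the epimers interconvert through the open aldehyde. The step has to choose between two diastereomeric bicycles (C17 arm or C15 arm as the tetrahydrofuran) and to avoid the two γ-lactones (O on C15 to C19, O on C17 to C14); all of these equilibrate under acid, and a γ-lactone cannot lactolize further because that would need trans-fused five-membered rings. The configuration of C11 should decide the outcome, since it places the hydroazulenyl group over the flattened lactone bridge in 24 but against the exo ester on the two-atom bridge in the alternative, and removal of methanol pulls the equilibrium to the doubly closed product.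

Step 17
Reactants: 24 bicyclic hydroxy lactone ester
Product: 25 methyl (1S,4S,5R,6R,8R)-4-(acetyloxy)-3-oxo-8-HAz-2,7-dioxabicyclo[3.2.1]octane-6-carboxylate
Conditions: Ac2O, pyridine, DMAP (cat.), CH2Cl2, rt
Reagents that add atoms: acetic anhydride, CC(=O)OC(C)=O
Why: DMAP-catalysed acylation esterifies the only free hydroxyl (C15, equatorial on the lactone ring).

Step 18
Reactants: 25 acetate ketal
Product: 26 ketone (8,8-(ethylenedioxy) of 25 replaced by 8-oxo)
Conditions: PPTS, acetone/H2O (10:1), 50 °C
Reagents that add atoms: water, O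
Why: Mild acid-catalysed ketal hydrolysis should spare the acetal-lactone, which is itself formed under acid, and the cis ring fusion should hold because epimerization at C10 would bring C1 cis to the bulky substituent on C9.

Step 19
Reactants: 26 ketone
Product: 27 CNP0215240.1, methyl (1S,4S,5R,6R,8R)-4-(acetyloxy)-3-oxo-8-[(1R,3aR,8aS)-1,4,4-trimethyl-8-methylidenedecahydroazulen-1-yl]-2,7-dioxabicyclo[3.2.1]octane-6-carboxylate
Conditions: Zn, CH2Br2, TiCl4, THF/CH2Cl2, 0 °C → rt
Reagents that add atoms: dibromomethane, BrCBr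
Why: Takai–Lombardo methylenation: the non-basic geminal dimetallic reagent methylenates the hindered, enolizable ketone without epimerizing C10 and leaves the lactone and both esters alone.

**Compound list**

1 | 3-methylcyclohex-2-en-1-one | CC1=CC(=O)CCC1 | starting material
2 | [(3,3-dimethylcyclohex-1-en-1-yl)oxy]trimethylsilane | C[Si](C)(C)OC1=CC(C)(C)CCC1 | intermediate
3 | [(5,5-dimethylbicyclo[4.1.0]heptan-1-yl)oxy]trimethylsilane, racemate, cis-fused by necessity | C[Si](C)(C)OC12CC1C(C)(C)CCC2 | intermediate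
4 | 3-chloro-4,4-dimethylcycloheptan-1-one, racemate | O=C1CC(Cl)C(C)(C)CCC1 | intermediate (not isolated)
5 | 4,4-dimethylcyclohept-2-en-1-one | O=C1C=CC(C)(C)CCC1 | intermediate
6 | [4-(trimethylsilyl)but-3-yn-1-yl]zinc (3R)-4,4-dimethyl-3-[4-(trimethylsilyl)but-3-yn-1-yl]cyclohept-1-en-1-olate | C[Si](C)(C)C#CCC[Zn]OC1=C[C@@H](CCC#C[Si](C)(C)C)C(C)(C)CCC1 | intermediate (not isolated)
7 | tert-butyl({(3R)-4,4-dimethyl-3-[4-(trimethylsilyl)but-3-yn-1-yl]cyclohept-1-en-1-yl}oxy)dimethylsilane | CC(C)(C)[Si](C)(C)OC1=C[C@@H](CCC#C[Si](C)(C)C)C(C)(C)CCC1 | intermediate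
8 | {[(3R)-3-(but-3-yn-1-yl)-4,4-dimethylcyclohept-1-en-1-yl]oxy}(tert-butyl)dimethylsilane | CC(C)(C)[Si](C)(C)OC1=C[C@@H](CCC#C)C(C)(C)CCC1 | intermediate
9 | (3aR,8aR)-8,8-dimethyl-3-methylideneoctahydroazulen-4(1H)-one (cis-fused) | O=C1CCCC(C)(C)[C@@H]2CCC(=C)[C@H]12 | intermediate
10 | (3aR,8aR)-4,4-(ethylenedioxy)-8,8-dimethyl-3-methylidenedecahydroazulene | O1CCOC12CCCC(C)(C)[C@@H]3CCC(=C)[C@H]23 | intermediate
11 | (1R,5S)-2-oxabicyclo[3.3.0]oct-6-en-3-one [(3aS,6aR)-3,3a,6,6a-tetrahydro-2H-cyclopenta[b]furan-2-one] | O=C1C[C@H]2C=CC[C@H]2O1 | starting material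
12 | potassium enolate of 11 | [K+].[O-]C1=C[C@H]2C=CC[C@H]2O1 | intermediate (not isolated)
13 | (3R,3aR,6aR)-3-hydroxy-3,3a,6,6a-tetrahydro-2H-cyclopenta[b]furan-2-one (hydroxyl exo) | O=C1[C@H](O)[C@H]2C=CC[C@H]2O1 | intermediate
14 | potassium (2R)-2-hydroxy-2-[(1S,5R)-5-hydroxycyclopent-2-en-1-yl]acetate | C1C=C[C@H]([C@@H](O)C(=O)[O-])[C@@H]1O.[K+] | intermediate (not isolated)
15 | methyl (2R)-2-hydroxy-2-[(1S,5R)-5-hydroxycyclopent-2-en-1-yl]acetate | C1C=C[C@H]([C@@H](O)C(=O)OC)[C@@H]1O | intermediate
16 | methyl (2R)-2-[(tert-butyldimethylsilyl)oxy]-2-[(1S,5R)-5-[(tert-butyldimethylsilyl)oxy]cyclopent-2-en-1-yl]acetate | C1C=C[C@H]([C@@H](O[Si](C)(C)C(C)(C)C)C(=O)OC)[C@@H]1O[Si](C)(C)C(C)(C)C | intermediate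
17 | methyl (2R)-2-[(tert-butyldimethylsilyl)oxy]-2-[(1S,5S)-5-[(tert-butyldimethylsilyl)oxy]-4-oxocyclopent-2-en-1-yl]acetate (silyloxy group and side chain cis) | O=C1C=C[C@H]([C@@H](O[Si](C)(C)C(C)(C)C)C(=O)OC)[C@@H]1O[Si](C)(C)C(C)(C)C | intermediate
18 | methyl (2R)-2-[(tert-butyldimethylsilyl)oxy]-2-[(1S,2R,5S)-5-[(tert-butyldimethylsilyl)oxy]-4-oxo-2-HAz-cyclopentyl]acetate (HAz trans to the side chain) | O1CCOC12CCCC(C)(C)[C@@H]3CC[C@@](C)([C@@H]4CC(=O)[C@@H](O[Si](C)(C)C(C)(C)C)[C@H]4[C@@H](O[Si](C)(C)C(C)(C)C)C(=O)OC)[C@H]23 | intermediate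
19 | trimethylsilyl enol ether of 18 toward C12 (4-[(trimethylsilyl)oxy]cyclopent-3-enyl; other centers as in 18) | O1CCOC12CCCC(C)(C)[C@@H]3CC[C@@](C)([C@@H]4C=C(O[Si](C)(C)C)[C@@H](O[Si](C)(C)C(C)(C)C)[C@H]4[C@@H](O[Si](C)(C)C(C)(C)C)C(=O)OC)[C@H]23 | intermediate
20 | (2S,3S,4R)-2,4-bis[(tert-butyldimethylsilyl)oxy]-5-methoxy-5-oxo-3-[(1R)-2-oxo-1-HAz-ethyl]pentanoic acid | O1CCOC12CCCC(C)(C)[C@@H]3CC[C@@](C)([C@H](C=O)[C@@H]([C@H](O[Si](C)(C)C(C)(C)C)C(=O)O)[C@@H](O[Si](C)(C)C(C)(C)C)C(=O)OC)[C@H]23 | intermediate (not isolated)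
21 | dimethyl (2S,3s,4R)-2,4-bis[(tert-butyldimethylsilyl)oxy]-3-[(1R)-2-oxo-1-HAz-ethyl]pentanedioate | O1CCOC12CCCC(C)(C)[C@@H]3CC[C@@](C)([C@H](C=O)[C@@H]([C@H](O[Si](C)(C)C(C)(C)C)C(=O)OC)[C@@H](O[Si](C)(C)C(C)(C)C)C(=O)OC)[C@H]23 | intermediate
22 | dimethyl (2S,3s,4R)-2,4-dihydroxy-3-[(1R)-2-oxo-1-HAz-ethyl]pentanedioate | O1CCOC12CCCC(C)(C)[C@@H]3CC[C@@](C)([C@H](C=O)[C@@H]([C@H](O)C(=O)OC)[C@@H](O)C(=O)OC)[C@H]23 | intermediate
23 | lactol from addition of the C17 hydroxyl to C12: methyl 5-hydroxy-3-[(1S)-1-hydroxy-2-methoxy-2-oxoethyl]-4-HAz-tetrahydrofuran-2-carboxylate (C12 epimer that can lactonize) | O1CCOC12CCCC(C)(C)[C@@H]3CC[C@@](C)([C@@H]4[C@H](O)O[C@@H](C(=O)OC)[C@@H]4[C@H](O)C(=O)OC)[C@H]23 | intermediate (not isolated)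
24 | methyl (1S,4S,5S,6R,8R)-4-hydroxy-3-oxo-8-HAz-2,7-dioxabicyclo[3.2.1]octane-6-carboxylate | O1CCOC12CCCC(C)(C)[C@@H]3CC[C@@](C)([C@@H]4[C@@H]5OC(=O)[C@@H](O)[C@H]4[C@H](C(=O)OC)O5)[C@H]23 | intermediate
25 | methyl (1S,4S,5R,6R,8R)-4-(acetyloxy)-3-oxo-8-HAz-2,7-dioxabicyclo[3.2.1]octane-6-carboxylate | O1CCOC12CCCC(C)(C)[C@@H]3CC[C@@](C)([C@@H]4[C@@H]5OC(=O)[C@@H](OC(C)=O)[C@H]4[C@H](C(=O)OC)O5)[C@H]23 | intermediate
26 | methyl (1S,4S,5R,6R,8R)-4-(acetyloxy)-3-oxo-8-[(1S,3aR,8aR)-1,4,4-trimethyl-8-oxodecahydroazulen-1-yl]-2,7-dioxabicyclo[3.2.1]octane-6-carboxylate | O=C1CCCC(C)(C)[C@@H]2CC[C@@](C)([C@@H]3[C@@H]4OC(=O)[C@@H](OC(C)=O)[C@H]3[C@H](C(=O)OC)O4)[C@H]12 | intermediate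
27 | CNP0215240.1, methyl (1S,4S,5R,6R,8R)-4-(acetyloxy)-3-oxo-8-[(1R,3aR,8aS)-1,4,4-trimethyl-8-methylidenedecahydroazulen-1-yl]-2,7-dioxabicyclo[3.2.1]octane-6-carboxylate | C=C1CCCC(C)(C)[C@@H]2CC[C@@](C)([C@@H]3[C@@H]4OC(=O)[C@@H](OC(C)=O)[C@H]3[C@H](C(=O)OC)O4)[C@H]12 | target

**Step count**

Total: 19 steps. Longest linear sequence: 15 steps (steps 1–7, then 12–19). The cyclopentenone branch is 4 steps (8–11).

**Steps most likely to fail**

1. Step 16 (cascade). The acid-catalysed equilibrium may not show enough bias: material could rest as γ-lactone or lactol isomers, or the diastereomeric bicycle could compete. The fallback replaces thermodynamic selection by a ring expansion in which ring geometry decides both bonds. It sets out from 19 and comes back at 25.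
   - Bromination of 19 with NBS (THF, −78 °C) should give the α-bromo ketone F1, brominated at C12.
   - HF·pyridine should then free the bromo diol F2.
   - Ag2O in CH2Cl2 should close the ether between O18 and C12 to the 2-oxabicyclo[2.2.1]heptan-6-one F3. Only the C17 hydroxyl can reach C12 (the C15 hydroxyl would have to form an oxetane), and the bromide epimers interconvert through the enol, so the epimer anti to the incoming oxygen is drained.
   - Acetylation (Ac2O, pyridine, DMAP) should give the acetate F4.
   - Baeyer–Villiger oxidation (mCPBA, NaHCO3, CH2Cl2) should then insert O13 between C12 and C14, because the α-alkoxy bridgehead carbon migrates in preference to the acetoxy-bearing C15, giving 25.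

2. Step 12 (fragment coupling). Hydrogen-atom transfer may isomerize the exocyclic alkene or reduce the enone faster than the hindered tertiary radical adds, and conversion may stall. The fallback generates the same radical by photoredox fragmentation of a tertiary oxalate. It sets out from 10 and comes back at 18.
   - Mukaiyama hydration of 10 (Co(acac)2, PhSiH3, O2, i-PrOH) should give the tertiary alcohol F5.
   - Acylation with methyl chlorooxoacetate (Et3N, DMAP) should give the methyl oxalate F6, and CsOH (1 equiv, THF/H2O) the cesium oxalate F7.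
   - Irradiation of F7 with 17 (Ir[dF(CF3)ppy]2(dtbbpy)PF6 1 mol %, blue LEDs, DME/DMF, H2O) should expel two molecules of CO2 and deliver the C9 radical to C11 with the same facial preferences, giving 18.

3. Step 11 (allylic oxidation). Hydrogen abstraction may be unselective (attack at the tertiary allylic C16–H with transposition) or over-oxidation may occur. The fallback installs the oxygen by an ene/[2,3]-sigmatropic sequence and oxidizes afterwards. It sets out from 16 and comes back at 17.
   - SeO2 (cat.) with t-BuOOH in CH2Cl2 should hydroxylate the allylic methylene with the double bond left in place, giving the allylic alcohol F8 (hydroxyl on C14, trans to the neighbouring silyloxy group).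
   - Dess–Martin periodinane should then give 17.

**Further compounds**

F1 | step 16 | methyl (2R)-2-[(tert-butyldimethylsilyl)oxy]-2-[3-bromo-5-[(tert-butyldimethylsilyl)oxy]-4-oxo-2-[(1R)-HAz]-cyclopentyl]acetate (bromine on C12, trans to HAz; other centers as in 18) | O1CCOC12CCCC(C)(C)[C@@H]3CC[C@@](C)([C@@H]4[C@@H](Br)C(=O)[C@@H](O[Si](C)(C)C(C)(C)C)[C@H]4[C@@H](O[Si](C)(C)C(C)(C)C)C(=O)OC)[C@H]23
F2 | step 16 | methyl (2R)-2-hydroxy-2-[3-bromo-5-hydroxy-4-oxo-2-[(1R)-HAz]-cyclopentyl]acetate (centers as in F1) | O1CCOC12CCCC(C)(C)[C@@H]3CC[C@@](C)([C@@H]4[C@@H](Br)C(=O)[C@@H](O)[C@H]4[C@@H](O)C(=O)OC)[C@H]23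
F3 | step 16 | methyl 5-hydroxy-6-oxo-7-HAz-2-oxabicyclo[2.2.1]heptane-3-carboxylate (C1 = C12, O2 = O18, C3 = C17, C4 = C16, C5 = C15, C6 = C14, C7 = C11) | O1CCOC12CCCC(C)(C)[C@@H]3CC[C@@](C)([C@@H]4[C@@H]5C(=O)[C@@H](O)[C@H]4[C@H](C(=O)OC)O5)[C@H]23
F4 | step 16 | methyl 5-(acetyloxy)-6-oxo-7-HAz-2-oxabicyclo[2.2.1]heptane-3-carboxylate | O1CCOC12CCCC(C)(C)[C@@H]3CC[C@@](C)([C@@H]4[C@@H]5C(=O)[C@@H](OC(C)=O)[C@H]4[C@H](C(=O)OC)O5)[C@H]23
F5 | step 12 | (3aR,8aR)-8,8-(ethylenedioxy)-1,4,4-trimethyldecahydroazulen-1-ol (hydroxyl on the convex face) | O1CCOC12CCCC(C)(C)[C@@H]3CC[C@@](C)(O)[C@H]23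
F6 | step 12 | methyl oxalate of F5 | O1CCOC12CCCC(C)(C)[C@@H]3CC[C@@](C)(OC(=O)C(=O)OC)[C@H]23
F7 | step 12 | cesium oxalate of F5 | O1CCOC12CCCC(C)(C)[C@@H]3CC[C@@](C)(OC(=O)C(=O)[O-])[C@H]23.[Cs+]
F8 | step 11 | methyl (2R)-2-[(tert-butyldimethylsilyl)oxy]-2-[5-[(tert-butyldimethylsilyl)oxy]-4-hydroxycyclopent-2-en-1-yl]acetate (4-hydroxyl trans to the 5-silyloxy group; other centers as in 16) | O[C@H]1C=C[C@H]([C@@H](O[Si](C)(C)C(C)(C)C)C(=O)OC)[C@@H]1O[Si](C)(C)C(C)(C)C
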